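**Plan**

- Numbering: isochroman-1-one (C1 carbonyl, O2 ring oxygen, C3 stereocentre, C4, C4a, C8 bearing OH, C8a); ring A is the benzene ring, ring B the lactone; side chain C1'–C15' with the alkene at C6'=C7'.
- Retrosynthesis: cut the O–CH3 bond of a protected C8 phenol, then C5'–C6' (alkyl–alkenyl coupling), then O2–C3 and C1–C8a together, which removes CO2 from ring B; the remaining C4a–C4 and C1'–C2' bonds lead back to epichlorohydrin.
- Forward: ring A is bought; epichlorohydrin is joined to ring A and then to a butenyl stub; iodine is placed on C8a and a tosylate on C3; one operation inserts CO2 between C8a and C3 and closes ring B; the chain is then completed and the phenol set free.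
- Enabling feature: C8a is the ring A carbon flanked by the C8 oxygen and the C4a side arm, and C3 lies three bonds from it (C8a–C4a–C4–C3), so a carboxylate on C8a reaches C3 through a six-membered transition state; the O–C(=O) unit of ring B is CO2 itself.
- Stereochemistry: C3 comes from (R)-epichlorohydrin, is carried as the (S)-carbinol and is inverted to (R) in the key step; the E alkene comes from syn-hydroalumination of dec-1-yne and a stereoretentive coupling.

Key step: step 5

Assumption: Grignard reagents 1 and 5 are used as bought THF solutions, and (R)-epichlorohydrin of high enantiomeric purity is used.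

**Step 1**
Reactants: 1 (3-methoxyphenyl)magnesium bromide; 2 (R)-epichlorohydrin
Product: 4 (R)-2-(3-methoxybenzyl)oxirane, via chlorohydrin 3 (not isolated)
Conditions: CuI (10 mol%), THF, −40 → 0 °C; then 4 M aq NaOH, rt
Reagents that add atoms: none
Why: Copper-catalysed aryl Grignard opening of the epoxide at its CH2 carbon should be much faster than direct displacement of chloride (which would give the enantiomer) and leaves the stereocentre untouched, and base then closes the chlorohydrin to the new epoxide (Williamson-type ring closure), so the (R) centre of 2 is carried into 4.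

**Step 2**
Reactants: 4 (R)-2-(3-methoxybenzyl)oxirane; 5 but-3-en-1-ylmagnesium bromide
Product: 6 (S)-1-(3-methoxyphenyl)hept-6-en-2-ol
Conditions: CuI (10 mol%), THF, −30 → 0 °C; then aq NH4Cl
Reagents that add atoms: none
Why: Copper-catalysed Grignard opening of a monosubstituted epoxide occurs by SN2 attack at the terminal carbon and does not touch the stereocentre; the descriptor changes from R to S only because the CIP ranking of the two carbon arms changes.

**Step 3**
Reactants: 6 (S)-1-(3-methoxyphenyl)hept-6-en-2-ol
Product: 8 (S)-1-(2-iodo-3-methoxyphenyl)hept-6-en-2-ol, via dilithio species 7 (not isolated)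
Conditions: n-BuLi (2.4 equiv), Et2O, 0 °C → rt; then ICH2CH2I, THF, −78 °C → rt; then H2O
Reagents that add atoms: 1,2-diiodoethane, ICCI
Why: Directed ortho-metalation: the lithium alkoxide (six-membered chelate) and the methoxy oxygen should both steer n-BuLi to the one ring carbon between them (the future C8a), and the aryllithium is iodinated by 1,2-diiodoethane with loss of ethene, the carbinol centre not being involved.

**Step 4**
Reactants: 8 (S)-1-(2-iodo-3-methoxyphenyl)hept-6-en-2-ol
Product: 9 (S)-1-(2-iodo-3-methoxyphenyl)hept-6-en-2-yl 4-methylbenzenesulfonate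
Conditions: TsCl, Et3N, DMAP (cat.), CH2Cl2, 0 °C → rt
Reagents that add atoms: p-toluenesulfonyl chloride, Cc1ccc(cc1)S(=O)(=O)Cl
Why: Sulfonylation of a secondary alcohol at oxygen (tosylation) turns the C3 oxygen into a leaving group with retention, since the C3–O bond is not broken.

**Step 5**
Reactants: 9 (S)-1-(2-iodo-3-methoxyphenyl)hept-6-en-2-yl 4-methylbenzenesulfonate
Product: 12 (R)-8-methoxy-3-(pent-4-en-1-yl)isochroman-1-one, via aryl Grignard 10 (not isolated), via chloromagnesium carboxylate 11 (not isolated)
Conditions: i-PrMgCl·LiCl (1.1 equiv), THF, −20 °C; CO2 (1 atm), −20 °C → rt; then THF exchanged for DMF, 60 °C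
Reagents that add atoms: carbon dioxide, O=C=O
Why: Iodine–magnesium exchange at C8a gives aryl Grignard 10, which adds to CO2 and so forms the C1–C8a bond; the carboxylate oxygen of 11 then attacks C3 from the side opposite the tosylate and forms the O2–C3 bond. The closest known reaction types are the Parham cyclization (halogen–metal exchange, capture of an electrophile, ring closure onto a side-chain leaving group) and the SN2 inversion of secondary sulfonates by carboxylates. Ring B closes in the 6-exo-tet mode. C3 is the only stereocentre formed and is controlled by the configuration of the tosylate: backside displacement should turn the (S)-sulfonate into the (R)-lactone. The step needs exchange at C–I before any attack on sulfonate sulfur or any elimination, which the low temperature and the low basicity of the magnesium reagent should secure. It also needs ring closure at oxygen to outrun elimination to the styrene and outside substitution by chloride (which would cost configuration), and the six-membered transition state and the weak basicity of the carboxylate favour this.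

**Step 6**
Reactants: 13 dec-1-yne
Product: 15 (E)-1-iododec-1-ene, via alkenylalane 14 (not isolated)
Conditions: i-Bu2AlH, hexane, 50 °C; then I2, THF, −50 → 0 °C
Reagents that add atoms: iodine, II
Why: Hydroalumination–iodination: syn addition of Al–H across the terminal alkyne puts aluminium on C1 trans to the chain, and iodinolysis of the alkenyl–aluminium bond proceeds with retention to give the E iodide.

**Step 7**
Reactants: 12 (R)-8-methoxy-3-(pent-4-en-1-yl)isochroman-1-one; 15 (E)-1-iododec-1-ene
Product: 17 (R)-8-methoxy-3-[(E)-pentadec-6-en-1-yl]isochroman-1-one, via alkylborane 16 (not isolated)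
Conditions: 9-BBN, THF, 0 °C → rt; then 15, Pd(dppf)Cl2 (5 mol%), AsPh3, Cs2CO3, DMF/H2O, rt
Reagents that add atoms: none
Why: B-alkyl Suzuki–Miyaura coupling: 9-BBN hydroborates the terminal alkene at C5' without touching the lactone, and the primary alkylborane couples with the alkenyl iodide under palladium catalysis with retention of the E geometry, which forms the C5'–C6' bond.

**Step 8**
Reactants: 17 (R)-8-methoxy-3-[(E)-pentadec-6-en-1-yl]isochroman-1-one
Product: 19 (R)-8-hydroxy-3-[(E)-pentadec-6-en-1-yl]isochroman-1-one (target), via aryloxydichloroborane 18 (not isolated)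
Conditions: BCl3, CH2Cl2, −78 → 0 °C; then H2O
Reagents that add atoms: none
Why: Lewis-acid ether cleavage: BCl3 chelates between the C1 carbonyl and the peri methoxy oxygen, so chloride removes only this methyl group, and the lactone, the C3 centre and the isolated alkene should stay untouched.

**Compound list**

1 | (3-methoxyphenyl)magnesium bromide | COc1cccc([Mg]Br)c1 | starting material
2 | (R)-epichlorohydrin, (R)-2-(chloromethyl)oxirane | ClC[C@H]1CO1 | starting material
3 | (R)-1-chloro-3-(3-methoxyphenyl)propan-2-ol | ClC[C@H](O)Cc1cccc(OC)c1 | intermediate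
4 | (R)-2-(3-methoxybenzyl)oxirane | COc1cccc(C[C@@H]2CO2)c1 | intermediate
5 | but-3-en-1-ylmagnesium bromide | C=CCC[Mg]Br | starting material
6 | (S)-1-(3-methoxyphenyl)hept-6-en-2-ol | COc1cccc(C[C@@H](O)CCCC=C)c1 | intermediate
7 | lithium (S)-1-(2-lithio-3-methoxyphenyl)hept-6-en-2-olate | COc1cccc(C[C@@H](O[Li])CCCC=C)c1[Li] | intermediate
8 | (S)-1-(2-iodo-3-methoxyphenyl)hept-6-en-2-ol | COc1cccc(C[C@@H](O)CCCC=C)c1I | intermediate
9 | (S)-1-(2-iodo-3-methoxyphenyl)hept-6-en-2-yl 4-methylbenzenesulfonate | COc1cccc(C[C@@H](OS(=O)(=O)c2ccc(C)cc2)CCCC=C)c1I | intermediate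
10 | [2-methoxy-6-[(S)-2-(tosyloxy)hept-6-en-1-yl]phenyl]magnesium chloride | COc1cccc(C[C@@H](OS(=O)(=O)c2ccc(C)cc2)CCCC=C)c1[Mg]Cl | intermediate
11 | chloromagnesium 2-methoxy-6-[(S)-2-(tosyloxy)hept-6-en-1-yl]benzoate | COc1cccc(C[C@@H](OS(=O)(=O)c2ccc(C)cc2)CCCC=C)c1C(=O)O[Mg]Cl | intermediate
12 | (R)-8-methoxy-3-(pent-4-en-1-yl)isochroman-1-one | C=CCCC[C@@H]1Cc2cccc(OC)c2C(=O)O1 | intermediate
13 | dec-1-yne | CCCCCCCCC#C | starting material
14 | (E)-dec-1-en-1-yl(diisobutyl)alane | CCCCCCCC/C=C/[Al](CC(C)C)CC(C)C | intermediate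
15 | (E)-1-iododec-1-ene | CCCCCCCC/C=C/I | intermediate
16 | (R)-3-[5-(9-borabicyclo[3.3.1]nonan-9-yl)pentyl]-8-methoxyisochroman-1-one | C(CCCC[C@@H]1Cc2cccc(OC)c2C(=O)O1)B3C4CCCC3CCC4 | intermediate
17 | (R)-8-methoxy-3-[(E)-pentadec-6-en-1-yl]isochroman-1-one | CCCCCCCC/C=C/CCCCC[C@@H]1Cc2cccc(OC)c2C(=O)O1 | intermediate
18 | (R)-8-(dichloroboryloxy)-3-[(E)-pentadec-6-en-1-yl]isochroman-1-one | CCCCCCCC/C=C/CCCCC[C@@H]1Cc2cccc(OB(Cl)Cl)c2C(=O)O1 | intermediate
19 | (R)-8-hydroxy-3-[(E)-pentadec-6-en-1-yl]isochroman-1-one | CCCCCCCC/C=C/CCCCC[C@@H]1Cc2cccc(O)c2C(=O)O1 | target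

**Count**

Total steps: 8. Longest linear sequence: 7 (steps 1, 2, 3, 4, 5, 7, 8).

**Steps most likely to fail**

Step 5. The aryl-magnesium centre may attack the sulfonate sulfur, the tosylate may be lost by elimination before or after carboxylation, or configuration may be eroded by halide substitution ahead of ring closure. The fallback sets out from 6 and comes back at 12; it needs no leaving group at C3 and closes ring B at the acyl carbon with retention. Mitsunobu esterification of 6 with 4-nitrobenzoic acid (PPh3, DIAD, THF) inverts C3 and should give (R)-1-(3-methoxyphenyl)hept-6-en-2-yl 4-nitrobenzoate F1. Saponification (LiOH, THF/H2O) should give (R)-1-(3-methoxyphenyl)hept-6-en-2-ol F2. Double deprotonation with n-BuLi in Et2O should give lithium (R)-1-(2-lithio-3-methoxyphenyl)hept-6-en-2-olate F3, which is quenched with CO2. Acidification should give (R)-2-(2-hydroxyhept-6-en-1-yl)-6-methoxybenzoic acid F4, which should close to 12 with TsOH (cat.) in toluene by ordinary lactonisation.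

Step 3. Lithiation may occur at other ring positions or at the benzylic CH2, or n-BuLi may attack the alkene, so that regioisomeric iodides form. The fallback sets out from 2 and comes back at 12; the halogen pattern is bought with the arene instead of being made by metalation.
- 2-Bromo-1-iodo-3-methoxybenzene F5 should undergo selective iodine–magnesium exchange (i-PrMgCl, THF, −40 °C) to (2-bromo-3-methoxyphenyl)magnesium chloride F6.
- F6 opens 2 under CuI catalysis to (R)-1-(2-bromo-3-methoxyphenyl)-3-chloropropan-2-ol F7, and NaOH closes this to (R)-2-(2-bromo-3-methoxybenzyl)oxirane F8.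
- Opening with 5 (CuI, THF) should give (S)-1-(2-bromo-3-methoxyphenyl)hept-6-en-2-ol F9, and tosylation should give (S)-1-(2-bromo-3-methoxyphenyl)hept-6-en-2-yl 4-methylbenzenesulfonate F10.
- Bromine–lithium exchange (t-BuLi, THF, −100 °C) should give [2-methoxy-6-[(S)-2-(tosyloxy)hept-6-en-1-yl]phenyl]lithium F11, CO2 should give lithium 2-methoxy-6-[(S)-2-(tosyloxy)hept-6-en-1-yl]benzoate F12, and warming in DMF should close ring B to 12 with inversion.

Step 7. The aqueous base may open the lactone, or slow transmetalation of the alkylborane may lead to protodeboronation or β-hydride elimination. The fallback sets out from 12 and comes back at 17; it replaces the borane coupling in aqueous base by a base-free organozinc coupling. Alkylborane 16, made as in step 7, is oxidised with NaBO3·4H2O to (R)-3-(5-hydroxypentyl)-8-methoxyisochroman-1-one F13. An Appel reaction (I2, PPh3, imidazole, CH2Cl2) should give (R)-3-(5-iodopentyl)-8-methoxyisochroman-1-one F14. Zinc insertion (Zn, LiCl, THF) should give [5-[(R)-8-methoxy-1-oxoisochroman-3-yl]pentyl]zinc iodide F15, and Negishi coupling with 15 (Pd(PPh3)4, THF, rt) should give 17 with retention of the E geometry.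

**Further compounds**

F1 | step 5 | (R)-1-(3-methoxyphenyl)hept-6-en-2-yl 4-nitrobenzoate | COc1cccc(C[C@H](OC(=O)c2ccc(cc2)[N+](=O)[O-])CCCC=C)c1
F2 | step 5 | (R)-1-(3-methoxyphenyl)hept-6-en-2-ol | COc1cccc(C[C@H](O)CCCC=C)c1
F3 | step 5 | lithium (R)-1-(2-lithio-3-methoxyphenyl)hept-6-en-2-olate | COc1cccc(C[C@H](O[Li])CCCC=C)c1[Li]
F4 | step 5 | (R)-2-(2-hydroxyhept-6-en-1-yl)-6-methoxybenzoic acid | COc1cccc(C[C@H](O)CCCC=C)c1C(=O)O
F5 | step 3 | 2-bromo-1-iodo-3-methoxybenzene | COc1cccc(I)c1Br
F6 | step 3 | (2-bromo-3-methoxyphenyl)magnesium chloride | COc1cccc([Mg]Cl)c1Br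
F7 | step 3 | (R)-1-(2-bromo-3-methoxyphenyl)-3-chloropropan-2-ol | ClC[C@H](O)Cc1cccc(OC)c1Br
F8 | step 3 | (R)-2-(2-bromo-3-methoxybenzyl)oxirane | COc1cccc(C[C@@H]2CO2)c1Br
F9 | step 3 | (S)-1-(2-bromo-3-methoxyphenyl)hept-6-en-2-ol | COc1cccc(C[C@@H](O)CCCC=C)c1Br
F10 | step 3 | (S)-1-(2-bromo-3-methoxyphenyl)hept-6-en-2-yl 4-methylbenzenesulfonate | COc1cccc(C[C@@H](OS(=O)(=O)c2ccc(C)cc2)CCCC=C)c1Br
F11 | step 3 | [2-methoxy-6-[(S)-2-(tosyloxy)hept-6-en-1-yl]phenyl]lithium | COc1cccc(C[C@@H](OS(=O)(=O)c2ccc(C)cc2)CCCC=C)c1[Li]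
F12 | step 3 | lithium 2-methoxy-6-[(S)-2-(tosyloxy)hept-6-en-1-yl]benzoate | COc1cccc(C[C@@H](OS(=O)(=O)c2ccc(C)cc2)CCCC=C)c1C(=O)O[Li]
F13 | step 7 | (R)-3-(5-hydroxypentyl)-8-methoxyisochroman-1-one | OCCCCC[C@@H]1Cc2cccc(OC)c2C(=O)O1
F14 | step 7 | (R)-3-(5-iodopentyl)-8-methoxyisochroman-1-one | ICCCCC[C@@H]1Cc2cccc(OC)c2C(=O)O1
F15 | step 7 | [5-[(R)-8-methoxy-1-oxoisochroman-3-yl]pentyl]zinc iodide | I[Zn]CCCCC[C@@H]1Cc2cccc(OC)c2C(=O)O1
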